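**Retrosynthetic overview**
- Feature: in unit 1 (the 4'-methoxyflavone half), the biaryl carbon C8 of ring A lies between C8a–O1 and C7–OH. These two oxygens are ortho and para to C4a, which carries the C4 carbonyl. Both positions can therefore be carried as fluorine until the biaryl bond exists.
- Last disconnections: the four O-benzyl groups (hydrogenolysis), then C7–O (displacement of a 7-fluorine by benzyl alcohol).
- Key disconnection O1–C8a: ring C of unit 1 comes from a 1-(2,4-difluoro-3-arylphenyl)-1,3-diketone, whose enolate oxygen displaces the ortho fluorine.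
- The diketone comes from a biaryl methyl ketone and 4-methoxybenzoyl chloride. The C8–C6'' bond comes from a Suzuki–Miyaura coupling of a 2,6-difluoroaryl iodide with a genkwanin-derived 6-boronate.
- Ring order: all rings of unit 2 come intact from genkwanin and ring A of unit 1 comes from 3,5-difluorophenol. Silicon is parked between the fluorines during the second lithiation and is later exchanged for iodine. Ring C of unit 1 is the only ring formed.

Key step: step 11

Assumption: the target SMILES carries no descriptor for the C8–C6'' axis, so the biaryl is prepared as the racemic mixture of atropisomers and no step controls axial configuration.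

**Step 1**
Reactants: 1 3,5-difluorophenol
Product: 2 1-(benzyloxy)-3,5-difluorobenzene
Conditions: BnBr, K2CO3, DMF, rt
Reagents that add atoms: benzyl bromide, BrCc1ccccc1
Why: Williamson ether synthesis, in which the acidic difluorophenol is alkylated on oxygen by the primary benzylic bromide, and the benzyl group is one that falls in the final hydrogenolysis.

**Step 2**
Reactants: 2 1-(benzyloxy)-3,5-difluorobenzene
Product: 4 [4-(benzyloxy)-2,6-difluorophenyl]trimethylsilane, via aryllithium 3 (not isolated)
Conditions: n-BuLi, THF, −78 °C; then Me3SiCl, −78 °C → rt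
Reagents that add atoms: chlorotrimethylsilane, C[Si](C)(C)Cl
Why: Directed ortho-metalation takes the most acidic ring C–H, the one flanked by both fluorines, and silylation follows; silicon rather than iodine is placed here because a 2,6-difluoroaryl iodide would suffer base-induced iodine migration (halogen dance) in the next lithiation, whereas the silane is inert and later marks the site for iodine.

**Step 3**
Reactants: 4 [4-(benzyloxy)-2,6-difluorophenyl]trimethylsilane; 5 N-methoxy-N-methylacetamide
Product: 8 1-[6-(benzyloxy)-2,4-difluoro-3-(trimethylsilyl)phenyl]ethan-1-one, via aryllithium 6 (not isolated), via tetrahedral lithium adduct 7 (not isolated)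
Conditions: n-BuLi, THF, −78 °C; then 5, −78 °C; cold 1 M HCl
Reagents that add atoms: none
Why: With the site between the fluorines blocked, directed ortho-metalation can only take one of the two equivalent positions flanked by fluorine and benzyloxy, and the Weinreb ketone synthesis stops at chelated adduct 7 so that only the methyl ketone is released on quench, the temperature being held at −78 °C to prevent loss of LiF to an aryne.

**Step 4**
Reactants: 8 1-[6-(benzyloxy)-2,4-difluoro-3-(trimethylsilyl)phenyl]ethan-1-one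
Product: 9 1-[6-(benzyloxy)-2,4-difluoro-3-iodophenyl]ethan-1-one
Conditions: ICl, CH2Cl2, 0 °C → rt
Reagents that add atoms: iodine monochloride, ClI
Why: Electrophilic ipso-iododesilylation, in which attack at the silicon-bearing carbon is favoured by the β-silicon effect and by the para benzyloxy group, so iodine should enter exactly between the two fluorines and not at the free C5–H.

**Step 5**
Reactants: 10 genkwanin
Product: 11 2-[4-(benzyloxy)phenyl]-5-hydroxy-7-methoxy-4H-chromen-4-one
Conditions: BnBr (1.05 equiv), K2CO3, DMF, rt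
Reagents that add atoms: benzyl bromide, BrCc1ccccc1
Why: Selective Williamson alkylation, since the 4'-OH is the free and more acidic phenol while the 5-OH is held in a hydrogen bond to the C4 carbonyl, so one equivalent of bromide at room temperature should react at O-4' only and make ring B less prone to iodination.

**Step 6**
Reactants: 11 2-[4-(benzyloxy)phenyl]-5-hydroxy-7-methoxy-4H-chromen-4-one
Product: 12 2-[4-(benzyloxy)phenyl]-5-hydroxy-6-iodo-7-methoxy-4H-chromen-4-one
Conditions: BnMe3N·ICl2, CaCO3, CH2Cl2–MeOH, rt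
Reagents that add atoms: benzyltrimethylammonium dichloroiodate, C[N+](C)(C)Cc1ccccc1.Cl[I-]Cl
Why: Electrophilic aromatic iodination of a chelated phenol, for which 5-hydroxy-7-alkoxyflavones are known to take iodine from dichloroiodate at C6, ortho to the free 5-OH, whereas 5-O-alkylated flavones react at C8, which is why the 5-OH stays free until after this step.

**Step 7**
Reactants: 12 2-[4-(benzyloxy)phenyl]-5-hydroxy-6-iodo-7-methoxy-4H-chromen-4-one
Product: 13 5-(benzyloxy)-2-[4-(benzyloxy)phenyl]-6-iodo-7-methoxy-4H-chromen-4-one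
Conditions: BnBr, K2CO3, DMF, 70 °C
Reagents that add atoms: benzyl bromide, BrCc1ccccc1
Why: Williamson ether synthesis under forcing conditions, where heat in a dipolar aprotic solvent breaks the hydrogen bond of the 5-OH to the carbonyl and lets the hindered phenoxide be alkylated, removing the acidic proton before the two palladium steps.

**Step 8**
Reactants: 13 5-(benzyloxy)-2-[4-(benzyloxy)phenyl]-6-iodo-7-methoxy-4H-chromen-4-one
Product: 14 5-(benzyloxy)-2-[4-(benzyloxy)phenyl]-7-methoxy-6-(4,4,5,5-tetramethyl-1,3,2-dioxaborolan-2-yl)-4H-chromen-4-one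
Conditions: B2pin2, PdCl2(dppf) (cat.), KOAc, 1,4-dioxane, 90 °C
Reagents that add atoms: bis(pinacolato)diboron, CC1(C)OB(OC1(C)C)B1OC(C)(C)C(C)(C)O1
Why: Miyaura borylation, in which zerovalent palladium inserts into the C6–I bond and the acetate-ligated arylpalladium transmetalates with the diboron reagent, the weak base KOAc leaving benzyl ethers and pyranone untouched and holding back homocoupling.

**Step 9**
Reactants: 9 1-[6-(benzyloxy)-2,4-difluoro-3-iodophenyl]ethan-1-one; 14 5-(benzyloxy)-2-[4-(benzyloxy)phenyl]-7-methoxy-6-(4,4,5,5-tetramethyl-1,3,2-dioxaborolan-2-yl)-4H-chromen-4-one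
Product: 15 6-[3-acetyl-4-(benzyloxy)-2,6-difluorophenyl]-5-(benzyloxy)-2-[4-(benzyloxy)phenyl]-7-methoxy-4H-chromen-4-one
Conditions: Pd(OAc)2 (cat.), SPhos, K3PO4, toluene–H2O, 90 °C
Reagents that add atoms: none
Why: Suzuki–Miyaura coupling, in which oxidative addition of zerovalent palladium into the electron-poor C–I bond flanked only by two small fluorines is easy, the bulky electron-rich SPhos ligand is the standard answer to a di-ortho-alkoxy boronate, and coupling at the methyl ketone stage keeps hot base away from a fluoroaryl diketone that would ring-close prematurely.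

**Step 10**
Reactants: 15 6-[3-acetyl-4-(benzyloxy)-2,6-difluorophenyl]-5-(benzyloxy)-2-[4-(benzyloxy)phenyl]-7-methoxy-4H-chromen-4-one; 16 4-methoxybenzoyl chloride
Product: 18 1-{6-(benzyloxy)-3-[5-(benzyloxy)-2-(4-(benzyloxy)phenyl)-7-methoxy-4-oxo-4H-chromen-6-yl]-2,4-difluorophenyl}-3-(4-methoxyphenyl)propane-1,3-dione, via lithium enolate 17 (not isolated)
Conditions: LiN(SiMe3)2 (2.2 equiv), THF, −78 °C; then 16, −78 → 0 °C; cold 1 M HCl
Reagents that add atoms: none
Why: Claisen-type C-acylation of a preformed lithium enolate, in which the methyl ketone is by far the most acidic site of 15, the second equivalent of amide base takes up the acidic diketone as it forms and so prevents double acylation, an acid chloride is preferred to a benzoate ester because no alkoxide is released that could attack the activated fluorines, and the low temperature keeps the lithium diketonate from cyclising.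

**Step 11**
Reactants: 18 1-{6-(benzyloxy)-3-[5-(benzyloxy)-2-(4-(benzyloxy)phenyl)-7-methoxy-4-oxo-4H-chromen-6-yl]-2,4-difluorophenyl}-3-(4-methoxyphenyl)propane-1,3-dione
Product: 20 5-(benzyloxy)-8-{5-(benzyloxy)-2-[4-(benzyloxy)phenyl]-7-methoxy-4-oxo-4H-chromen-6-yl}-7-fluoro-2-(4-methoxyphenyl)-4H-chromen-4-one, via potassium enolate 19 (not isolated)
Conditions: K2CO3 (3 equiv), dry DMF (0.02 M), 80 °C
Reagents that add atoms: none
Why: K2CO3 removes the acidic proton between the two carbonyl groups of 18 to give delocalised enolate 19, whose oxygen on the anisyl-bearing carbon adds to the fluorine-bearing ring carbon ortho to the aroyl group (the future C8a), giving a Meisenheimer anion that is stabilised by that aroyl carbonyl and inductively by the second fluorine, and loss of fluoride then forms O1–C8a. The closest known reaction is the carbonate-mediated cyclisation of 1-(2-fluoroaryl)-1,3-diketones to flavones, an intramolecular SNAr O-arylation. Ring C of unit 1 is closed as a six-membered ring by addition–elimination at an sp2 carbon, the Z-enolate holding its oxygen within bonding distance of that carbon only. No stereocentre is formed and the C8–C6'' axis stays racemic. Three selectivities are needed: ortho over para fluorine is secured by reach, since the para carbon cannot be attained in any reasonable ring and intermolecular attack is held back by dilution; fluorine over the benzyloxy group on the other ortho carbon is secured by the greater electrophilicity of C–F and the better leaving group; and O- over C-attack is secured because the enolate carbon could only close a four-membered ring. Because the leaving group fixes where O1 enters, the 8-aryl and not the 6-aryl flavone is the only constitutional outcome, a question that a 2,6-dihydroxyaryl diketone would leave open.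

**Step 12**
Reactants: 20 5-(benzyloxy)-8-{5-(benzyloxy)-2-[4-(benzyloxy)phenyl]-7-methoxy-4-oxo-4H-chromen-6-yl}-7-fluoro-2-(4-methoxyphenyl)-4H-chromen-4-one
Product: 21 5,7-bis(benzyloxy)-8-{5-(benzyloxy)-2-[4-(benzyloxy)phenyl]-7-methoxy-4-oxo-4H-chromen-6-yl}-2-(4-methoxyphenyl)-4H-chromen-4-one
Conditions: BnOH, NaH, THF, 0 °C; then 20 in DMF, rt → 60 °C
Reagents that add atoms: benzyl alcohol, OCc1ccccc1
Why: Intermolecular SNAr, in which C7 is para to C4a so that the Meisenheimer charge is delocalised into the now coplanar C4 carbonyl as in known alkoxide and amine displacements on 7-fluorochromones, fluoride is by far the best leaving group present, and exchange at the 5- and 5''-benzyloxy carbons would be degenerate.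

**Step 13**
Reactants: 21 5,7-bis(benzyloxy)-8-{5-(benzyloxy)-2-[4-(benzyloxy)phenyl]-7-methoxy-4-oxo-4H-chromen-6-yl}-2-(4-methoxyphenyl)-4H-chromen-4-one
Product: 22 5,7-dihydroxy-8-[5-hydroxy-2-(4-hydroxyphenyl)-7-methoxy-4-oxo-4H-chromen-6-yl]-2-(4-methoxyphenyl)-4H-chromen-4-one (target)
Conditions: H2 (1 atm), 10% Pd/C, THF–MeOH, rt
Reagents that add atoms: none
Why: Catalytic hydrogenolysis of all four benzyl aryl ethers at atmospheric pressure, under which the two methyl ethers are inert and the cross-conjugated C2=C3 bonds of flavones are normally not reduced, should free the 5-, 7-, 5''- and 4'''-hydroxy groups and give the target.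

**Compound list**
1 | 3,5-difluorophenol | Oc1cc(F)cc(F)c1 | starting material
2 | 1-(benzyloxy)-3,5-difluorobenzene | Fc1cc(F)cc(OCc2ccccc2)c1 | intermediate
3 | [4-(benzyloxy)-2,6-difluorophenyl]lithium | [Li]c1c(F)cc(OCc2ccccc2)cc1F | intermediate
4 | [4-(benzyloxy)-2,6-difluorophenyl]trimethylsilane | C[Si](C)(C)c1c(F)cc(OCc2ccccc2)cc1F | intermediate
5 | N-methoxy-N-methylacetamide | CC(=O)N(C)OC | starting material
6 | [6-(benzyloxy)-2,4-difluoro-3-(trimethylsilyl)phenyl]lithium | [Li]c1c(F)c([Si](C)(C)C)c(F)cc1OCc1ccccc1 | intermediate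
7 | lithium 1-[6-(benzyloxy)-2,4-difluoro-3-(trimethylsilyl)phenyl]-1-[methoxy(methyl)amino]ethan-1-olate (racemic, centre lost on collapse) | CC(O[Li])(N(C)OC)c1c(F)c([Si](C)(C)C)c(F)cc1OCc1ccccc1 | intermediate
8 | 1-[6-(benzyloxy)-2,4-difluoro-3-(trimethylsilyl)phenyl]ethan-1-one | CC(=O)c1c(F)c([Si](C)(C)C)c(F)cc1OCc1ccccc1 | intermediate
9 | 1-[6-(benzyloxy)-2,4-difluoro-3-iodophenyl]ethan-1-one | CC(=O)c1c(F)c(I)c(F)cc1OCc1ccccc1 | intermediate
10 | genkwanin (5-hydroxy-2-(4-hydroxyphenyl)-7-methoxy-4H-chromen-4-one) | COc1cc(O)c2c(=O)cc(-c3ccc(O)cc3)oc2c1 | starting material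
11 | 2-[4-(benzyloxy)phenyl]-5-hydroxy-7-methoxy-4H-chromen-4-one | COc1cc(O)c2c(=O)cc(-c3ccc(OCc4ccccc4)cc3)oc2c1 | intermediate
12 | 2-[4-(benzyloxy)phenyl]-5-hydroxy-6-iodo-7-methoxy-4H-chromen-4-one | COc1cc2oc(-c3ccc(OCc4ccccc4)cc3)cc(=O)c2c(O)c1I | intermediate
13 | 5-(benzyloxy)-2-[4-(benzyloxy)phenyl]-6-iodo-7-methoxy-4H-chromen-4-one | COc1cc2oc(-c3ccc(OCc4ccccc4)cc3)cc(=O)c2c(OCc3ccccc3)c1I | intermediate
14 | 5-(benzyloxy)-2-[4-(benzyloxy)phenyl]-7-methoxy-6-(4,4,5,5-tetramethyl-1,3,2-dioxaborolan-2-yl)-4H-chromen-4-one | COc1cc2oc(-c3ccc(OCc4ccccc4)cc3)cc(=O)c2c(OCc3ccccc3)c1B1OC(C)(C)C(C)(C)O1 | intermediate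
15 | 6-[3-acetyl-4-(benzyloxy)-2,6-difluorophenyl]-5-(benzyloxy)-2-[4-(benzyloxy)phenyl]-7-methoxy-4H-chromen-4-one | CC(=O)c1c(OCc2ccccc2)cc(F)c(-c2c(OC)cc3oc(-c4ccc(OCc5ccccc5)cc4)cc(=O)c3c2OCc2ccccc2)c1F | intermediate
16 | 4-methoxybenzoyl chloride | COc1ccc(cc1)C(Cl)=O | starting material
17 | lithium enolate of 15 | [Li]OC(=C)c1c(OCc2ccccc2)cc(F)c(-c2c(OC)cc3oc(-c4ccc(OCc5ccccc5)cc4)cc(=O)c3c2OCc2ccccc2)c1F | intermediate
18 | 1-{6-(benzyloxy)-3-[5-(benzyloxy)-2-(4-(benzyloxy)phenyl)-7-methoxy-4-oxo-4H-chromen-6-yl]-2,4-difluorophenyl}-3-(4-methoxyphenyl)propane-1,3-dione | COc1ccc(cc1)C(=O)CC(=O)c1c(OCc2ccccc2)cc(F)c(-c2c(OC)cc3oc(-c4ccc(OCc5ccccc5)cc4)cc(=O)c3c2OCc2ccccc2)c1F | intermediate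
19 | potassium enolate of 18 (delocalised, geometry not fixed) | [K+].COc1ccc(cc1)C([O-])=CC(=O)c1c(OCc2ccccc2)cc(F)c(-c2c(OC)cc3oc(-c4ccc(OCc5ccccc5)cc4)cc(=O)c3c2OCc2ccccc2)c1F | intermediate
20 | 5-(benzyloxy)-8-{5-(benzyloxy)-2-[4-(benzyloxy)phenyl]-7-methoxy-4-oxo-4H-chromen-6-yl}-7-fluoro-2-(4-methoxyphenyl)-4H-chromen-4-one (racemic axis) | COc1ccc(-c2cc(=O)c3c(OCc4ccccc4)cc(F)c(-c4c(OC)cc5oc(-c6ccc(OCc7ccccc7)cc6)cc(=O)c5c4OCc4ccccc4)c3o2)cc1 | intermediate
21 | 5,7-bis(benzyloxy)-8-{5-(benzyloxy)-2-[4-(benzyloxy)phenyl]-7-methoxy-4-oxo-4H-chromen-6-yl}-2-(4-methoxyphenyl)-4H-chromen-4-one (racemic axis) | COc1ccc(-c2cc(=O)c3c(OCc4ccccc4)cc(OCc4ccccc4)c(-c4c(OC)cc5oc(-c6ccc(OCc7ccccc7)cc6)cc(=O)c5c4OCc4ccccc4)c3o2)cc1 | intermediate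
22 | 5,7-dihydroxy-8-[5-hydroxy-2-(4-hydroxyphenyl)-7-methoxy-4-oxo-4H-chromen-6-yl]-2-(4-methoxyphenyl)-4H-chromen-4-one (CNP0253922.0) | COc1ccc(-c2cc(=O)c3c(O)cc(O)c(-c4c(OC)cc5oc(-c6ccc(O)cc6)cc(=O)c5c4O)c3o2)cc1 | target

**Step count**
Total step count: 13.
Longest linear sequence: 9 steps. This is steps 1–4 followed by 9–13 from 3,5-difluorophenol, and the branch from genkwanin (steps 5–8 followed by 9–13) has the same length.

**Steps most likely to fail**

1. **Step 9, Suzuki–Miyaura coupling.**
   - Risk: transmetalation from a boronate flanked by two alkoxy groups is slow. Protodeboronation, or palladium-catalysed α-arylation of the methyl ketone, may then outrun biaryl formation.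
   - Fallback: the polarity is reversed and boron is dropped. The fallback sets out from 9. Zinc dust activated by LiCl in THF should insert into the electron-poor C–I bond without touching the ketone, giving [3-acetyl-4-(benzyloxy)-2,6-difluorophenyl]zinc iodide F1.
   - A Negishi coupling of this weakly basic arylzinc with iodoflavone 13 (Pd(OAc)2, RuPhos, THF, 60 °C) comes back to the route at 15. Step 8 is then not needed.

2. **Step 12, displacement of the 7-fluorine.**
   - Risk: the fluorine-bearing carbon is screened by the neighbouring flavonyl group and is activated only by a vinylogous-ester carbonyl. Conjugate addition of alkoxide at C2 or C2'' with opening of a pyranone ring, or exchange of the 7''-methoxy group, may therefore compete with the slow substitution.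
   - Fallback: the para oxygen is installed before any pyranone of unit 1 and before the biaryl bond. The fallback sets out from 9. Benzyl alcohol and Cs2CO3 in DMF should displace the para fluorine, because the ortho one is wedged between acetyl and iodine. This gives 1-[4,6-bis(benzyloxy)-2-fluoro-3-iodophenyl]ethan-1-one F2.
   - Suzuki–Miyaura coupling of F2 with 14 under the conditions of step 9 gives 6-[3-acetyl-4,6-bis(benzyloxy)-2-fluorophenyl]-5-(benzyloxy)-2-[4-(benzyloxy)phenyl]-7-methoxy-4H-chromen-4-one F3.
   - Acylation with 16 as in step 10 gives 1-{4,6-bis(benzyloxy)-3-[5-(benzyloxy)-2-(4-(benzyloxy)phenyl)-7-methoxy-4-oxo-4H-chromen-6-yl]-2-fluorophenyl}-3-(4-methoxyphenyl)propane-1,3-dione F4.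
   - The same enolate SNAr closure (K2CO3, DMF, 100 °C) on the single remaining fluorine comes back to the route at 21.

3. **Step 11, enolate SNAr ring closure.**
   - Risk: the aroyl carbonyl is twisted out of the ring plane by its two ortho substituents, and the reacting carbon is shielded by the flavonyl group, so addition may be slow. Retro-Claisen cleavage of the diketone by traces of water, or attack on the para fluorine by dimethylamine released from hot DMF, may then take over.
   - Fallback: the ring is closed before the biaryl bond is made, when only an iodine stands next to the fluorine. The fallback sets out from 9. Acylation with LiN(SiMe3)2 and 16 gives 1-[6-(benzyloxy)-2,4-difluoro-3-iodophenyl]-3-(4-methoxyphenyl)propane-1,3-dione F5.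
   - K2CO3 in DMF closes F5 to 5-(benzyloxy)-7-fluoro-8-iodo-2-(4-methoxyphenyl)-4H-chromen-4-one F6.
   - In F6 the iodine is still flanked only by fluorine and the tied-back ring oxygen. A Suzuki–Miyaura coupling with 14 (Pd(OAc)2, SPhos, K3PO4) comes back to the route at 20.

**Further compounds**
F1 | step 9 | [3-acetyl-4-(benzyloxy)-2,6-difluorophenyl]zinc iodide | CC(=O)c1c(F)c([Zn]I)c(F)cc1OCc1ccccc1
F2 | step 12 | 1-[4,6-bis(benzyloxy)-2-fluoro-3-iodophenyl]ethan-1-one | CC(=O)c1c(F)c(I)c(OCc2ccccc2)cc1OCc1ccccc1
F3 | step 12 | 6-[3-acetyl-4,6-bis(benzyloxy)-2-fluorophenyl]-5-(benzyloxy)-2-[4-(benzyloxy)phenyl]-7-methoxy-4H-chromen-4-one | CC(=O)c1c(OCc2ccccc2)cc(OCc2ccccc2)c(-c2c(OC)cc3oc(-c4ccc(OCc5ccccc5)cc4)cc(=O)c3c2OCc2ccccc2)c1F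
F4 | step 12 | 1-{4,6-bis(benzyloxy)-3-[5-(benzyloxy)-2-(4-(benzyloxy)phenyl)-7-methoxy-4-oxo-4H-chromen-6-yl]-2-fluorophenyl}-3-(4-methoxyphenyl)propane-1,3-dione | COc1ccc(cc1)C(=O)CC(=O)c1c(OCc2ccccc2)cc(OCc2ccccc2)c(-c2c(OC)cc3oc(-c4ccc(OCc5ccccc5)cc4)cc(=O)c3c2OCc2ccccc2)c1F
F5 | step 11 | 1-[6-(benzyloxy)-2,4-difluoro-3-iodophenyl]-3-(4-methoxyphenyl)propane-1,3-dione | COc1ccc(cc1)C(=O)CC(=O)c1c(OCc2ccccc2)cc(F)c(I)c1F
F6 | step 11 | 5-(benzyloxy)-7-fluoro-8-iodo-2-(4-methoxyphenyl)-4H-chromen-4-one | COc1ccc(-c2cc(=O)c3c(OCc4ccccc4)cc(F)c(I)c3o2)cc1
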